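0.633 is the number I carry from the south-west run: over each interval between readings I divide the target gained by the mean substrate standing in the flask, in shares of the charge, and the sum is the catalyst dose.

| flask | substrate | free catalyst | remark | time |
|---|---|---|---|---|
| north-west | 23 mM (fed, over 50 min) | 1.2 mM | run made earlier |  |
| south-west | 23 mM (fed, over 50 min) | 2.2 mM | run made earlier |  |
| epsilon | 23 mM | 2.0 mM | everything together at the start | 50 min |
| zeta | 23 mM (fed, over 50 min) | 3.0 mM |  | 50 min |

| north-west: time / min | north-west: target / % | south-west: time / min | south-west: target / % |
|---|---|---|---|
| 4.00 | 1 | 12.0 | 3 |
| 10.0 | 5 | 25.0 | 9 |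
| 20.0 | 5 | 40.0 | 15 |
| 50.0 | 15 | 50.0 | 18 |

(standard deviation of a reading: 2 percentage points)

- what was read earlier has a scatter of 2 percentage points, one standard deviation
- candidate steps: substrate + free catalyst -> catalyst intermediate; catalyst intermediate -> free catalyst + target; free catalyst <-> dormant form; target -> over-reaction product
- percentages count the whole charge, also what has not yet gone in

* which of the two ends with the higher amount of target, in percent of the substrate charged ("neither" if they lie within 2 percentage points) (epsilon / zeta / neither)
* target at the end, in percent of the substrate charged, epsilon
* target at the end, in percent of the substrate charged, zeta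

My assumption, which the readings do not prove, is a rate κ·c_substrate, pseudo-first-order, with κ proportional to c_free catalyst and with the same fall over time in south-west, epsilon and zeta alike. Charged at once, this integrates in closed form: the target share is one minus exp(−dose).

The ladder starts with κ. In south-west it falls from 0.0238 min⁻¹ in the first interval to 0.00408 min⁻¹ in the last, a halving time of 15.3 min. This halving time, read off readings with their scatter, is shorter than the feed of 50 min, so I take the catalyst in south-west to fade while most substrate is still outside. Slowest is the late substrate lifetime, 245 min, so I expect substrate left in both epsilon and zeta.

Scaled by catalyst, the dose gives epsilon 43.8%; south-west's last reading, scaled likewise, gives zeta 24.5%. North-west sums to 0.816 with less catalyst, against the proportion; its readings carry a scatter of 2 percentage points, and I keep the south-west value.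

The forecast gives 21% for epsilon and 25% for zeta: “Zeta probably wins, moderately confidently”. My reckoning puts epsilon ahead, so it parts from the forecast on epsilon and on the winner.

The flask gives 39.3% for epsilon and 22.1% for zeta, so epsilon ends higher.

    substrate + free catalyst → catalyst intermediate (k = 12.3 M⁻¹ min⁻¹)
    catalyst intermediate → free catalyst + target (k = 14.6 min⁻¹)
    free catalyst ⇌ dormant form (K = 5.20, k = 0.0543 min⁻¹)
    target → over-reaction product (k = 9.30 × 10⁻⁵ min⁻¹)

The main reason for the gap to zeta is the way the substrate goes in: epsilon, fed instead at its own 2.0 mM of free catalyst, ends at 15.7%, not 39.3%. The result of epsilon as charged corresponds to a dose of 0.499, against my 0.576. For the neighbour of epsilon with 3.4 mM of free catalyst, the dose gives 62.4%; the computed flask ends at 57.2%.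

The runs are simulated from invented constants; noise was put on by code.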